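**Plan**
- Cuts, in retrosynthetic order: the two ester C–O bonds (O2–angeloyl, O4–epoxyacyl); C8=C9 and C9–C10 of ring A; C5–C6 of ring C; C6–C7 and C1–C11 of ring B; C4–C5 and C2–C3 of the chain.
- Forward: the chain C7–C1–C2–C3–C4 is built from the hydroxy ester; ring B arises by keteniminium–alkene [2+2] cycloaddition; C5 is added as an isopropenyl ketone and turned into the enol silane; ring C closes in the key step; ring A closes by phosphonate olefination; the two esters come last.
- Enabling feature: the bond C5–C6 joins the CMe2 carbon to a ring B methine that lies β to C8 through C7. C6 can therefore be the β-carbon of a 1-acetylcyclobutene (C7=C6, C8 = acetyl carbon) and C5 the carbon end of a C4=C5 enol silane on the C1 side chain. Their union closes ring C (C1–C2–C3–C4–C5–C6–C7) and gives rings B and C as a bicyclo[4.1.1]octane.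
- Stereochemistry: C2 by chelation-controlled aldol from the (S)-hydroxy ester, whose own centre is later erased; C1 and C11 in the cycloaddition under control of C2; C6 by the tether; C7 by equilibration during ring A closure; C4 by hydride delivery from O2 (Evans–Tishchenko), which also differentiates the two hydroxyls; the epoxide by Sharpless epoxidation; the angelate geometry from angelic acid.

Key step: step 14

Locants used below: C1 = ring B carbon with the methyl group and the side chain; C2 = carbinol that becomes the angelate; C3 = CH2; C4 = carbinol that becomes the epoxy ester; C5 = CMe2; C6 = ring B CH bonded to C5; C7 and C11 = the other ring B CH carbons (C7 bonded to C8); C8(Me)=C9–C10(=O) = enone bridge; ring A = C6 to C11; ring B = C1, C7, C6, C11; ring C = C1 to C7.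

Remark: the Michael adduct and its successors are drawn as the C7 epimer with the acetyl group anti to the four-carbon bridge; C7 is α to a ketone, so either epimer converges under the basic conditions of the ring A closure.

Step 1
Reactants: 1 methyl (2S)-3-hydroxy-2-methylpropanoate
Product: 2 methyl (2S)-3-(benzyloxy)-2-methylpropanoate
Conditions: BnOC(=NH)CCl3, TfOH (cat.), CH2Cl2/cyclohexane, rt
Reagents that add atoms: benzyl 2,2,2-trichloroacetimidate, N=C(OCc1ccccc1)C(Cl)(Cl)Cl
Why: Acid-catalysed O-benzylation with a trichloroacetimidate protects the primary alcohol without base, so the α-stereocentre of the ester should not epimerise.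

Step 2
Reactants: 2 methyl (2S)-3-(benzyloxy)-2-methylpropanoate
Product: 3 (2S)-3-(benzyloxy)-2-methylpropanal
Conditions: i-Bu2AlH, CH2Cl2, −78 °C
Reagents that add atoms: none
Why: Partial reduction of the ester by the aluminium hydride at low temperature stops at the aldehyde, which is used at once so that its α-centre is kept.

Step 3
Reactants: 3 (2S)-3-(benzyloxy)-2-methylpropanal
Product: 4 methyl (3R,4S)-5-(benzyloxy)-3-hydroxy-4-methylpentanoate
Conditions: TiCl4, CH2=C(OMe)OSiMe2t-Bu, CH2Cl2, −78 °C; aq. NaHCO3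
Reagents that add atoms: tert-butyl[(1-methoxyethenyl)oxy]dimethylsilane, C=C(OC)O[Si](C)(C)C(C)(C)C
Why: Chelation-controlled Mukaiyama aldol addition, in which TiCl4 ties the aldehyde and β-benzyloxy oxygens into a six-membered chelate and the silyl ketene acetal attacks the face opposite the α-methyl group, should set the new carbinol centre (C2, R) anti to that methyl group.

Step 4
Reactants: 4 methyl (3R,4S)-5-(benzyloxy)-3-hydroxy-4-methylpentanoate
Product: 5 methyl (3R,4S)-5-(benzyloxy)-3-[(tert-butyldimethylsilyl)oxy]-4-methylpentanoate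
Conditions: t-BuMe2SiOTf, 2,6-lutidine, CH2Cl2, −78 to 0 °C
Reagents that add atoms: tert-butyldimethylsilyl trifluoromethanesulfonate, CC(C)(C)[Si](C)(C)OS(=O)(=O)C(F)(F)F
Why: Silylation of the secondary alcohol with a silyl triflate and a hindered pyridine base protects O2 for the basic, organometallic and Lewis acidic steps ahead without touching a stereocentre.

Step 5
Reactants: 5 methyl (3R,4S)-5-(benzyloxy)-3-[(tert-butyldimethylsilyl)oxy]-4-methylpentanoate
Product: 6 methyl (3R,4S)-3-[(tert-butyldimethylsilyl)oxy]-5-hydroxy-4-methylpentanoate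
Conditions: H2, Pd/C, EtOAc, rt
Reagents that add atoms: none
Why: Hydrogenolysis of the benzyl ether frees the primary alcohol under neutral conditions that leave silyl ether and ester intact, and the δ-hydroxy ester is carried on directly to avoid lactonisation.

Step 6
Reactants: 6 methyl (3R,4S)-3-[(tert-butyldimethylsilyl)oxy]-5-hydroxy-4-methylpentanoate
Product: 7 (2R,3R)-3-[(tert-butyldimethylsilyl)oxy]-5-methoxy-2-methyl-5-oxopentanoic acid
Conditions: TEMPO (cat.), PhI(OAc)2, MeCN/H2O, rt
Reagents that add atoms: water, O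
Why: Nitroxyl-catalysed oxidation with PhI(OAc)2 in aqueous acetonitrile takes the primary alcohol through the aldehyde hydrate to the acid and spares the silyl ether, while any epimerisation α to the acid is harmless because that centre is erased in step 8.

Step 7
Reactants: 7 (2R,3R)-3-[(tert-butyldimethylsilyl)oxy]-5-methoxy-2-methyl-5-oxopentanoic acid
Product: 9 methyl (3R,4R)-3-[(tert-butyldimethylsilyl)oxy]-4-methyl-5-oxo-5-(pyrrolidin-1-yl)pentanoate, via mixed carbonic anhydride 8 (not isolated)
Conditions: i-BuOCOCl, N-methylmorpholine, THF, −15 °C; pyrrolidine, −15 °C to rt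
Reagents that add atoms: pyrrolidine, C1CCNC1
Why: Acylation of a secondary amine through the mixed carbonic anhydride gives the tertiary amide needed as the keteniminium precursor, and the methyl ester is not attacked at this temperature.

Step 8
Reactants: 9 methyl (3R,4R)-3-[(tert-butyldimethylsilyl)oxy]-4-methyl-5-oxo-5-(pyrrolidin-1-yl)pentanoate; 10 allyl benzyl ether
Product: 13 methyl (3R)-3-{(1R,2R)-2-[(benzyloxy)methyl]-1-methyl-4-oxocyclobutyl}-3-[(tert-butyldimethylsilyl)oxy]propanoate, via keteniminium triflate 11 (not isolated), via cyclobutaniminium triflate 12 (not isolated)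
Conditions: Tf2O, 2,4,6-collidine, ClCH2CH2Cl, −25 °C to rt; 10 (excess), 80 °C; aq. NaHCO3
Reagents that add atoms: water, O
Why: In this keteniminium–alkene [2+2] cycloaddition the terminal alkene carbon attacks C7 past the small methyl group, and ring closure at C1 should place the benzyloxymethyl group trans to the bulky side chain and occur anti to the C2–O bond of the allylic-strain-minimised conformer (C2–H in the enamine plane), which sets C1 and C11 as drawn and erases the old methyl-bearing centre before the iminium salt is hydrolysed.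

Step 9
Reactants: 13 methyl (3R)-3-{(1R,2R)-2-[(benzyloxy)methyl]-1-methyl-4-oxocyclobutyl}-3-[(tert-butyldimethylsilyl)oxy]propanoate
Product: 15 methyl (3R)-3-{(1R,4R)-4-[(benzyloxy)methyl]-1-methyl-2-[(trifluoromethanesulfonyl)oxy]cyclobut-2-en-1-yl}-3-[(tert-butyldimethylsilyl)oxy]propanoate, via potassium enolate 14 (not isolated)
Conditions: KN(SiMe3)2, THF, −78 °C; PhNTf2
Reagents that add atoms: N-phenylbis(trifluoromethanesulfonimide), O=S(=O)(N(c1ccccc1)S(=O)(=O)C(F)(F)F)C(F)(F)F
Why: Enol triflate formation by kinetic deprotonation at C6, the only enolisable position of the ketone since C1 is quaternary, and O-sulfonylation of the enolate, with the less acidic ester α-protons left alone.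

Step 10
Reactants: 15 methyl (3R)-3-{(1R,4R)-4-[(benzyloxy)methyl]-1-methyl-2-[(trifluoromethanesulfonyl)oxy]cyclobut-2-en-1-yl}-3-[(tert-butyldimethylsilyl)oxy]propanoate
Product: 16 (3R)-3-{(1R,4R)-4-[(benzyloxy)methyl]-1-methyl-2-[(trifluoromethanesulfonyl)oxy]cyclobut-2-en-1-yl}-3-[(tert-butyldimethylsilyl)oxy]-N-methoxy-N-methylpropanamide
Conditions: MeNH(OMe)·HCl, AlMe3, CH2Cl2, 0 °C to rt
Reagents that add atoms: N,O-dimethylhydroxylamine hydrochloride, CNOC.Cl
Why: Aluminium amide aminolysis of the methyl ester (Weinreb amide formation) prepares the C4 carbonyl for a single Grignard addition, and the enol triflate is inert to AlMe3.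

Step 11
Reactants: 16 (3R)-3-{(1R,4R)-4-[(benzyloxy)methyl]-1-methyl-2-[(trifluoromethanesulfonyl)oxy]cyclobut-2-en-1-yl}-3-[(tert-butyldimethylsilyl)oxy]-N-methoxy-N-methylpropanamide
Product: 17 (5R)-5-{(1R,4R)-4-[(benzyloxy)methyl]-1-methyl-2-[(trifluoromethanesulfonyl)oxy]cyclobut-2-en-1-yl}-5-[(tert-butyldimethylsilyl)oxy]-2-methylpent-1-en-3-one
Conditions: CH2=C(Me)MgBr, THF, −20 to 0 °C; cold aq. HCl/NH4Cl
Reagents that add atoms: isopropenylmagnesium bromide, C=C(C)[Mg]Br
Why: Weinreb ketone synthesis, in which the Grignard adduct is held as a chelate and gives the isopropenyl ketone on acidic quench, introduces C5 with both methyl carbons and keeps the released amine from adding to the enone.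

Step 12
Reactants: 17 (5R)-5-{(1R,4R)-4-[(benzyloxy)methyl]-1-methyl-2-[(trifluoromethanesulfonyl)oxy]cyclobut-2-en-1-yl}-5-[(tert-butyldimethylsilyl)oxy]-2-methylpent-1-en-3-one
Product: 18 (3R,4R)-3-[(benzyloxy)methyl]-4-{(1R)-1-[(tert-butyldimethylsilyl)oxy]-4-methyl-3-[(triethylsilyl)oxy]pent-3-en-1-yl}-4-methylcyclobut-1-en-1-yl trifluoromethanesulfonate
Conditions: Et3SiH, RhCl(PPh3)3 (cat.), toluene, 50 °C
Reagents that add atoms: triethylsilane, CC[SiH](CC)CC
Why: Rhodium-catalysed 1,4-hydrosilylation of the β-unsubstituted enone puts hydride on the terminal CH2 and silicon on oxygen, so the C4=C5 enol silane forms regiospecifically with no isomer towards C3, and the triflate and ring alkene are not reduced.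

Step 13
Reactants: 18 (3R,4R)-3-[(benzyloxy)methyl]-4-{(1R)-1-[(tert-butyldimethylsilyl)oxy]-4-methyl-3-[(triethylsilyl)oxy]pent-3-en-1-yl}-4-methylcyclobut-1-en-1-yl trifluoromethanesulfonate
Product: 19 1-[(3R,4S)-3-[(benzyloxy)methyl]-4-{(1R)-1-[(tert-butyldimethylsilyl)oxy]-4-methyl-3-[(triethylsilyl)oxy]pent-3-en-1-yl}-4-methylcyclobut-1-en-1-yl]ethan-1-one
Conditions: CO (3 atm), Me4Sn, Pd(PPh3)4 (cat.), LiCl, THF, 55 °C
Reagents that add atoms: carbon monoxide, [C-]#[O+]; tetramethylstannane, C[Sn](C)(C)C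
Why: Carbonylative Stille coupling (oxidative addition of zerovalent palladium into the cyclobutenyl triflate, CO insertion, methyl transfer from tin) installs the C7 acetyl group under neutral conditions that the enol silane should survive.

Step 14
Reactants: 19 1-[(3R,4S)-3-[(benzyloxy)methyl]-4-{(1R)-1-[(tert-butyldimethylsilyl)oxy]-4-methyl-3-[(triethylsilyl)oxy]pent-3-en-1-yl}-4-methylcyclobut-1-en-1-yl]ethan-1-one
Product: 21 (2R)-7-acetyl-8-[(benzyloxy)methyl]-2-[(tert-butyldimethylsilyl)oxy]-1,5,5-trimethylbicyclo[4.1.1]octan-4-one (position 8 = C11; both one-carbon-bridge substituents anti to the C2–C5 bridge), via trichlorotitanium enolate 20 (not isolated)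
Conditions: TiCl4, CH2Cl2, −78 °C; aq. NaHCO3
Reagents that add atoms: none
Why: TiCl4 binds the acetyl oxygen and makes C6 electrophilic; the C4=C5 enol silane on the C1 side chain attacks through C5, silicon leaves as Et3SiCl, and the titanium enolate across C7=C8 is protonated at work-up. The closest known reaction type is the intramolecular Mukaiyama–Michael addition of a tetrasubstituted enol silane that forms a quaternary carbon, together with conjugate additions to strained 1-acylcyclobutenes. Ring C closes in a 7-endo-trig mode counted through C7 (7-exo-trig counted through C11); the four-atom tether spans the C1···C6 diagonal of the four-membered ring comfortably and the cyclobutene loses its olefinic strain. C6 is fixed by the tether, because C5 can reach only the face of the cyclobutene that carries the C1 side chain, and C7 is set on protonation but remains epimerisable α to the acetyl group. The step needs C5 rather than C3 to be the nucleophile and C6 rather than the carbonyl carbon to be attacked: the first is secured by the regiospecific enol silane of step 12, the second by the soft silyl enol ether and by the C11 benzyloxymethyl group lying on the far face, away from the incoming carbon.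

Step 15
Reactants: 21 (2R)-7-acetyl-8-[(benzyloxy)methyl]-2-[(tert-butyldimethylsilyl)oxy]-1,5,5-trimethylbicyclo[4.1.1]octan-4-one
Product: 22 (2R)-7-acetyl-8-[(benzyloxy)methyl]-2-hydroxy-1,5,5-trimethylbicyclo[4.1.1]octan-4-one
Conditions: HF·pyridine, THF, 0 °C to rt
Reagents that add atoms: none
Why: Acidic fluoride desilylation frees O2 without the retro-aldol cleavage that a basic fluoride source could cause in the β-hydroxy ketone.

Step 16
Reactants: 22 (2R)-7-acetyl-8-[(benzyloxy)methyl]-2-hydroxy-1,5,5-trimethylbicyclo[4.1.1]octan-4-one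
Product: 23 (2R,4R)-7-acetyl-8-[(benzyloxy)methyl]-4-hydroxy-1,5,5-trimethylbicyclo[4.1.1]octan-2-yl acetate
Conditions: SmI2 (cat.), CH3CHO, THF, −10 °C
Reagents that add atoms: acetaldehyde, CC=O
Why: Evans–Tishchenko reduction, in which the samarium-bound hemiacetal of O2 and acetaldehyde delivers hydride to C4 from the side of O2, should give the trans (2,4-anti) C4 alcohol and leave O2 as its acetate, so the two hydroxyls emerge differentiated while the C8 ketone, lacking a β-hydroxyl, is not reduced.

Step 17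
Reactants: 23 (2R,4R)-7-acetyl-8-[(benzyloxy)methyl]-4-hydroxy-1,5,5-trimethylbicyclo[4.1.1]octan-2-yl acetate
Product: 24 (2R,4R)-7-acetyl-4-hydroxy-8-(hydroxymethyl)-1,5,5-trimethylbicyclo[4.1.1]octan-2-yl acetate
Conditions: H2, Pd/C, EtOAc, rt
Reagents that add atoms: none
Why: Hydrogenolysis of the benzyl ether frees the C10 alcohol and leaves ketone, acetate and the hindered alcohol untouched.

Step 18
Reactants: 24 (2R,4R)-7-acetyl-4-hydroxy-8-(hydroxymethyl)-1,5,5-trimethylbicyclo[4.1.1]octan-2-yl acetate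
Product: 25 (2R,4R)-7-acetyl-8-formyl-4-hydroxy-1,5,5-trimethylbicyclo[4.1.1]octan-2-yl acetate
Conditions: TEMPO (cat.), PhI(OAc)2, CH2Cl2, rt
Reagents that add atoms: none
Why: Nitroxyl-catalysed oxidation is selective for the primary alcohol over the neopentyl secondary C4 alcohol and gives the C10 aldehyde under non-epimerising conditions.

Step 19
Reactants: 25 (2R,4R)-7-acetyl-8-formyl-4-hydroxy-1,5,5-trimethylbicyclo[4.1.1]octan-2-yl acetate
Product: 26 (2R,4R)-7-acetyl-8-[2-(dimethoxyphosphoryl)acetyl]-4-hydroxy-1,5,5-trimethylbicyclo[4.1.1]octan-2-yl acetate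
Conditions: (MeO)2P(O)CHN2, SnCl2, CH2Cl2, rt
Reagents that add atoms: dimethyl (diazomethyl)phosphonate, COP(=O)(OC)C=[N+]=[N-]
Why: Roskamp homologation (SnCl2-promoted addition of the diazo compound to the aldehyde, then 1,2-hydride shift with loss of N2) gives the β-ketophosphonate and supplies C9, and ketones do not react, so the C8 acetyl group is untouched.

Step 20
Reactants: 26 (2R,4R)-7-acetyl-8-[2-(dimethoxyphosphoryl)acetyl]-4-hydroxy-1,5,5-trimethylbicyclo[4.1.1]octan-2-yl acetate
Product: 27 tricyclic enone with ring A closed [C8(Me)=C9–C10(=O)], O2 acetate and free C4 hydroxyl (2R,4R)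
Conditions: K2CO3, 18-crown-6, toluene, 80 °C
Reagents that add atoms: none
Why: Intramolecular Horner–Wadsworth–Emmons olefination of the C8 methyl ketone by the C9 phosphonate carbanion closes ring A as the 3-methylcyclohexenone; only the isomer with both C7 and C11 substituents anti to the four-carbon bridge can cyclise, and both centres, each α to a ketone, equilibrate under the base, so C7 ends as required.

Step 21
Reactants: 28 (2E)-2-methylbut-2-en-1-ol
Product: 29 [(2R,3R)-2,3-dimethyloxiran-2-yl]methanol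
Conditions: Ti(OiPr)4 (cat.), D-(−)-diisopropyl tartrate (cat.), t-BuOOH, 4 Å sieves, CH2Cl2, −20 °C
Reagents that add atoms: tert-butyl hydroperoxide, CC(C)(C)OO
Why: Sharpless asymmetric epoxidation with the D-(−)-tartrate ligand delivers oxygen to the face that gives the (2R,3R)-epoxy alcohol, and the E alkene fixes the cis relation of the two methyl groups.

Step 22
Reactants: 29 [(2R,3R)-2,3-dimethyloxiran-2-yl]methanol
Product: 30 (2S,3R)-2,3-dimethyloxirane-2-carboxylic acid
Conditions: RuCl3 (cat.), NaIO4, CCl4/MeCN/H2O, rt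
Reagents that add atoms: sodium periodate, [Na+].[O-]I(=O)(=O)=O; water, O
Why: Ruthenium tetroxide oxidation generated from RuCl3 and NaIO4 converts the primary alcohol into the acid without opening the epoxide, so both centres are kept (the descriptor at C2 changes only by priority).

Step 23
Reactants: 27 tricyclic enone with O2 acetate and free C4 hydroxyl; 30 (2S,3R)-2,3-dimethyloxirane-2-carboxylic acid
Product: 32 tricyclic enone with O2 acetate and O4 (2S,3R)-2,3-dimethyloxirane-2-carboxylate, via epoxy acid mixed anhydride 31 (not isolated)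
Conditions: 30, 2,4,6-Cl3C6H2COCl, Et3N, THF, rt; then 27, DMAP, toluene, 40 °C
Reagents that add atoms: none
Why: Yamaguchi esterification through the mixed 2,4,6-trichlorobenzoic anhydride acylates the only free hydroxyl (C4) with retention at every centre.

Step 24
Reactants: 32 tricyclic enone with O2 acetate and O4 epoxy ester
Product: 33 tricyclic enone with free C2 hydroxyl and O4 (2S,3R)-2,3-dimethyloxirane-2-carboxylate
Conditions: K2CO3, MeOH, 0 °C
Reagents that add atoms: none
Why: Base-catalysed methanolysis removes the unhindered acetyl group while the ester of the α-quaternary epoxy acid, far more hindered at its acyl carbon, should persist, and acyl migration is excluded because O2 and O4 lie on opposite sides of ring C.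

Step 25
Reactants: 33 tricyclic enone with free C2 hydroxyl and O4 epoxy ester; 34 angelic acid
Product: 36 CNP0149458.1, via angelic mixed anhydride 35 (not isolated)
Conditions: 34, 2,4,6-Cl3C6H2COCl, Et3N, toluene, rt; then 33, toluene, 80 °C
Reagents that add atoms: none
Why: Yamaguchi-type acylation of the C2 alcohol by the preformed mixed anhydride, run without a nucleophilic catalyst, should transfer the angeloyl group at its less hindered carbonyl with the Z geometry intact.

**Compound list**
1 | methyl (2S)-3-hydroxy-2-methylpropanoate | COC(=O)[C@@H](C)CO | starting material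
2 | methyl (2S)-3-(benzyloxy)-2-methylpropanoate | COC(=O)[C@@H](C)COCc1ccccc1 | intermediate
3 | (2S)-3-(benzyloxy)-2-methylpropanal | O=C[C@@H](C)COCc1ccccc1 | intermediate
4 | methyl (3R,4S)-5-(benzyloxy)-3-hydroxy-4-methylpentanoate | COC(=O)C[C@@H](O)[C@@H](C)COCc1ccccc1 | intermediate
5 | methyl (3R,4S)-5-(benzyloxy)-3-[(tert-butyldimethylsilyl)oxy]-4-methylpentanoate | COC(=O)C[C@@H](O[Si](C)(C)C(C)(C)C)[C@@H](C)COCc1ccccc1 | intermediate
6 | methyl (3R,4S)-3-[(tert-butyldimethylsilyl)oxy]-5-hydroxy-4-methylpentanoate | COC(=O)C[C@@H](O[Si](C)(C)C(C)(C)C)[C@@H](C)CO | intermediate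
7 | (2R,3R)-3-[(tert-butyldimethylsilyl)oxy]-5-methoxy-2-methyl-5-oxopentanoic acid | COC(=O)C[C@@H](O[Si](C)(C)C(C)(C)C)[C@@H](C)C(=O)O | intermediate
8 | isobutyl carbonic mixed anhydride of acid 7 | COC(=O)C[C@@H](O[Si](C)(C)C(C)(C)C)[C@@H](C)C(=O)OC(=O)OCC(C)C | intermediate
9 | methyl (3R,4R)-3-[(tert-butyldimethylsilyl)oxy]-4-methyl-5-oxo-5-(pyrrolidin-1-yl)pentanoate | COC(=O)C[C@@H](O[Si](C)(C)C(C)(C)C)[C@@H](C)C(=O)N1CCCC1 | intermediate
10 | allyl benzyl ether | C=CCOCc1ccccc1 | starting material
11 | keteniminium triflate from amide 9 (C7=C1 cumulene, N-pyrrolidinium) | COC(=O)C[C@@H](O[Si](C)(C)C(C)(C)C)C(C)=C=[N+]1CCCC1.[O-]S(=O)(=O)C(F)(F)F | intermediate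
12 | cyclobutaniminium triflate (pyrrolidinium iminium of ketone 13, same configuration) | COC(=O)C[C@@H](O[Si](C)(C)C(C)(C)C)[C@]1(C)C(=[N+]2CCCC2)C[C@H]1COCc1ccccc1.[O-]S(=O)(=O)C(F)(F)F | intermediate
13 | methyl (3R)-3-{(1R,2R)-2-[(benzyloxy)methyl]-1-methyl-4-oxocyclobutyl}-3-[(tert-butyldimethylsilyl)oxy]propanoate (CH2OBn cis to the ring methyl) | COC(=O)C[C@@H](O[Si](C)(C)C(C)(C)C)[C@]1(C)C(=O)C[C@H]1COCc1ccccc1 | intermediate
14 | potassium enolate of ketone 13 (C7–O, C7=C6) | COC(=O)C[C@@H](O[Si](C)(C)C(C)(C)C)[C@]1(C)C([O-])=C[C@H]1COCc1ccccc1.[K+] | intermediate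
15 | methyl (3R)-3-{(1R,4R)-4-[(benzyloxy)methyl]-1-methyl-2-[(trifluoromethanesulfonyl)oxy]cyclobut-2-en-1-yl}-3-[(tert-butyldimethylsilyl)oxy]propanoate | COC(=O)C[C@@H](O[Si](C)(C)C(C)(C)C)[C@]1(C)C(OS(=O)(=O)C(F)(F)F)=C[C@H]1COCc1ccccc1 | intermediate
16 | (3R)-3-{(1R,4R)-4-[(benzyloxy)methyl]-1-methyl-2-[(trifluoromethanesulfonyl)oxy]cyclobut-2-en-1-yl}-3-[(tert-butyldimethylsilyl)oxy]-N-methoxy-N-methylpropanamide | CON(C)C(=O)C[C@@H](O[Si](C)(C)C(C)(C)C)[C@]1(C)C(OS(=O)(=O)C(F)(F)F)=C[C@H]1COCc1ccccc1 | intermediate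
17 | (5R)-5-{(1R,4R)-4-[(benzyloxy)methyl]-1-methyl-2-[(trifluoromethanesulfonyl)oxy]cyclobut-2-en-1-yl}-5-[(tert-butyldimethylsilyl)oxy]-2-methylpent-1-en-3-one | C=C(C)C(=O)C[C@@H](O[Si](C)(C)C(C)(C)C)[C@]1(C)C(OS(=O)(=O)C(F)(F)F)=C[C@H]1COCc1ccccc1 | intermediate
18 | (3R,4R)-3-[(benzyloxy)methyl]-4-{(1R)-1-[(tert-butyldimethylsilyl)oxy]-4-methyl-3-[(triethylsilyl)oxy]pent-3-en-1-yl}-4-methylcyclobut-1-en-1-yl trifluoromethanesulfonate | CC[Si](CC)(CC)OC(=C(C)C)C[C@@H](O[Si](C)(C)C(C)(C)C)[C@]1(C)C(OS(=O)(=O)C(F)(F)F)=C[C@H]1COCc1ccccc1 | intermediate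
19 | 1-[(3R,4S)-3-[(benzyloxy)methyl]-4-{(1R)-1-[(tert-butyldimethylsilyl)oxy]-4-methyl-3-[(triethylsilyl)oxy]pent-3-en-1-yl}-4-methylcyclobut-1-en-1-yl]ethan-1-one | CC[Si](CC)(CC)OC(=C(C)C)C[C@@H](O[Si](C)(C)C(C)(C)C)[C@]1(C)C(C(C)=O)=C[C@H]1COCc1ccccc1 | intermediate
20 | trichlorotitanium enolate (C7=C8) of diketone 21 | CC(C)(C)[Si](C)(C)O[C@@H]1CC(=O)C(C)(C)[C@@H]2[C@@H](COCc3ccccc3)[C@@]1(C)C2=C(C)O[Ti](Cl)(Cl)Cl | intermediate
21 | (2R)-7-acetyl-8-[(benzyloxy)methyl]-2-[(tert-butyldimethylsilyl)oxy]-1,5,5-trimethylbicyclo[4.1.1]octan-4-one; acetyl and CH2OBn anti to the C2–C5 bridge, OSi on the side of position 8 | CC(C)(C)[Si](C)(C)O[C@@H]1CC(=O)C(C)(C)[C@@H]2[C@@H](COCc3ccccc3)[C@@]1(C)[C@H]2C(C)=O | intermediate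
22 | (2R)-7-acetyl-8-[(benzyloxy)methyl]-2-hydroxy-1,5,5-trimethylbicyclo[4.1.1]octan-4-one | O[C@@H]1CC(=O)C(C)(C)[C@@H]2[C@@H](COCc3ccccc3)[C@@]1(C)[C@H]2C(C)=O | intermediate
23 | (2R,4R)-7-acetyl-8-[(benzyloxy)methyl]-4-hydroxy-1,5,5-trimethylbicyclo[4.1.1]octan-2-yl acetate (O2 and O4 trans) | CC(=O)O[C@@H]1C[C@@H](O)C(C)(C)[C@@H]2[C@@H](COCc3ccccc3)[C@@]1(C)[C@H]2C(C)=O | intermediate
24 | (2R,4R)-7-acetyl-4-hydroxy-8-(hydroxymethyl)-1,5,5-trimethylbicyclo[4.1.1]octan-2-yl acetate | CC(=O)O[C@@H]1C[C@@H](O)C(C)(C)[C@@H]2[C@@H](CO)[C@@]1(C)[C@H]2C(C)=O | intermediate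
25 | (2R,4R)-7-acetyl-8-formyl-4-hydroxy-1,5,5-trimethylbicyclo[4.1.1]octan-2-yl acetate | CC(=O)O[C@@H]1C[C@@H](O)C(C)(C)[C@@H]2[C@@H](C=O)[C@@]1(C)[C@H]2C(C)=O | intermediate
26 | (2R,4R)-7-acetyl-8-[2-(dimethoxyphosphoryl)acetyl]-4-hydroxy-1,5,5-trimethylbicyclo[4.1.1]octan-2-yl acetate | CC(=O)O[C@@H]1C[C@@H](O)C(C)(C)[C@@H]2[C@@H](C(=O)CP(=O)(OC)OC)[C@@]1(C)[C@H]2C(C)=O | intermediate
27 | tricyclic enone (rings A, B, C) with O2 acetate and free C4 hydroxyl | CC(=O)O[C@@H]1C[C@@H](O)C(C)(C)[C@@H]2[C@H]3C(=O)C=C(C)[C@@H]2[C@]31C | intermediate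
28 | (2E)-2-methylbut-2-en-1-ol | C/C=C(\C)CO | starting material
29 | [(2R,3R)-2,3-dimethyloxiran-2-yl]methanol | OC[C@@]1(C)O[C@@H]1C | intermediate
30 | (2S,3R)-2,3-dimethyloxirane-2-carboxylic acid | OC(=O)[C@@]1(C)O[C@@H]1C | intermediate
31 | (2S,3R)-2,3-dimethyloxirane-2-carboxylic 2,4,6-trichlorobenzoic anhydride | O=C(OC(=O)c1c(Cl)cc(Cl)cc1Cl)[C@@]1(C)O[C@@H]1C | intermediate
32 | tricyclic enone with O2 acetate and O4 (2S,3R)-2,3-dimethyloxirane-2-carboxylate | CC(=O)O[C@@H]1C[C@@H](OC(=O)[C@@]2(C)O[C@@H]2C)C(C)(C)[C@@H]2[C@H]3C(=O)C=C(C)[C@@H]2[C@]31C | intermediate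
33 | tricyclic enone with free C2 hydroxyl and O4 (2S,3R)-2,3-dimethyloxirane-2-carboxylate | O[C@@H]1C[C@@H](OC(=O)[C@@]2(C)O[C@@H]2C)C(C)(C)[C@@H]2[C@H]3C(=O)C=C(C)[C@@H]2[C@]31C | intermediate
34 | angelic acid, (2Z)-2-methylbut-2-enoic acid | C/C=C(/C)C(=O)O | starting material
35 | (2Z)-2-methylbut-2-enoic 2,4,6-trichlorobenzoic anhydride | C/C=C(/C)C(=O)OC(=O)c1c(Cl)cc(Cl)cc1Cl | intermediate
36 | CNP0149458.1: tricyclic enone with C2 angelate and C4 (2S,3R)-2,3-dimethyloxirane-2-carboxylate | C/C=C(/C)C(=O)O[C@@H]1C[C@@H](OC(=O)[C@@]2(C)O[C@@H]2C)C(C)(C)[C@@H]2[C@H]3C(=O)C=C(C)[C@@H]2[C@]31C | target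

**Step count**
Total: 25 steps. Longest linear sequence: 23 steps (steps 1–20 and 23–25); steps 21–22 make the epoxy acid.

**Steps most likely to fail**

Step 8. What may go wrong: the ester carbonyl oxygen may capture the keteniminium carbon, or the β-silyloxy group may be lost before the alkene adds; the ring closure at C1 may also show poor facial selectivity. The fallback sets out from acid 7. Oxalyl chloride with catalytic DMF gives acid chloride F1. Et3N then releases ketene F2 in the presence of 10, and EtAlCl2 at −78 °C promotes a Lewis acid-activated ketene–alkene [2+2] cycloaddition. This runs at low temperature, avoids the cationic amide adducts, and is expected to place the larger ketene substituent trans to the alkene substituent. It comes back to the route at cyclobutanone 13.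

Step 14. What may go wrong: protodesilylation of the hindered enol silane, or Lewis acid-induced oligomerisation of the acetylcyclobutene, may outrun C5–C6 bond formation. The fallback sets out from enone triflate 17. Carbonylative coupling under the conditions of step 13 gives bis-enone F3. [(Ph3P)CuH]6 in toluene transfers hydride to the unsubstituted terminus of the isopropenyl ketone and generates copper enolate F4 with the same C4=C5 regiochemistry. F4 adds to C6 in a reductive Michael cyclisation, and protonation at work-up returns to diketone 21.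

Step 20. What may go wrong: the phosphonate carbanion may fail to add to the hindered C8 ketone, or the oxaphosphetane may fail to collapse within the strained bicyclo[3.1.1]heptenone. The fallback sets out from aldehyde 25. SnCl2-promoted homologation with allyl diazoacetate gives β-keto allyl ester F5. A TiCl4/pyridine-mediated intramolecular Knoevenagel condensation onto the C8 ketone (Lewis acid activation of the ketone, dehydration of a doubly activated aldol) gives alkylidene keto ester F6. Pd(PPh3)4 and morpholine then remove the allyl group with decarboxylation (Tsuji–Trost deallylation) and return to enone 27.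

Further compounds
F1 | step 8 | methyl (3R,4R)-5-chloro-3-[(tert-butyldimethylsilyl)oxy]-4-methyl-5-oxopentanoate (acid chloride of 7) | COC(=O)C[C@@H](O[Si](C)(C)C(C)(C)C)[C@@H](C)C(Cl)=O
F2 | step 8 | methyl (3R)-3-[(tert-butyldimethylsilyl)oxy]-4-methyl-5-oxopent-4-enoate (ketene) | COC(=O)C[C@@H](O[Si](C)(C)C(C)(C)C)C(C)=C=O
F3 | step 14 | (5R)-5-{(1S,4R)-2-acetyl-4-[(benzyloxy)methyl]-1-methylcyclobut-2-en-1-yl}-5-[(tert-butyldimethylsilyl)oxy]-2-methylpent-1-en-3-one (bis-enone) | C=C(C)C(=O)C[C@@H](O[Si](C)(C)C(C)(C)C)[C@]1(C)C(C(C)=O)=C[C@H]1COCc1ccccc1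
F4 | step 14 | copper enolate (C4=C5) of the isopropyl ketone derived from F3 | CC(C)=C(O[Cu])C[C@@H](O[Si](C)(C)C(C)(C)C)[C@]1(C)C(C(C)=O)=C[C@H]1COCc1ccccc1
F5 | step 20 | allyl 3-oxopropanoate at C11 of the bicycle (β-keto allyl ester; O2 acetate, C4 hydroxyl, C7 acetyl) | CC(=O)O[C@@H]1C[C@@H](O)C(C)(C)[C@@H]2[C@@H](C(=O)CC(=O)OCC=C)[C@@]1(C)[C@H]2C(C)=O
F6 | step 20 | tricyclic enone 27 bearing an allyl ester at C9 | CC(=O)O[C@@H]1C[C@@H](O)C(C)(C)[C@@H]2[C@H]3C(=O)C(C(=O)OCC=C)=C(C)[C@@H]2[C@]31C
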